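Count the target in turnovers of the catalyst, that is, target over catalyst charge, and take that count to grow with the square of time. At the start neither the gas nor the solid is in solution; both earlier runs begin flat, then steepen with no bend up to their last readings.

| flask | solid substrate | gas phase | catalyst | remark | time |
|---|---|---|---|---|---|
| winter | 39 mM | 5.2 mM (held) | 1.6 mol% | run made earlier |  |
| noon | 39 mM | 5.2 mM (held) | 2.5 mol% | run made earlier |  |
| flask | 39 mM | 5.2 mM (held) | 3.3 mol% |  | 3.0 min |

- winter (time / min: target / %): 0.250: 1; 0.417: 2; 0.667: 2; 1.00: 3; 1.50: 3; 2.50: 5; 4.00: 11
- noon (time / min: target / %): 0.200: 0; 0.500: 1; 1.00: 2; 1.50: 5; 2.00: 5; 3.00: 10; 4.00: 16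

(standard deviation of a reading: 1.5 percentage points)

- solid substrate is a solid; its amount is given per volume of the solution
- at the start none of the solid substrate is in solution
- at the start none of the gas phase is in solution

- how much target there is at 3.0 min, in percent of the solid substrate charged
- concentration of dissolved gas in solution at 3.0 min, in percent of saturation

Under that rule one constant draws the curve. The last reading of the winter run gives 1.53 min and that of the noon run 1.58 min. Their mean, 1.55 min, is the first-turnover time, the moment at which the target equals the catalyst charge. The loading rose by a factor 1.56 between the runs, yet this time moved by 0.0500 min. The reckoning here therefore freezes dissolved gas near saturation, without a figure, as the readings give no uptake time.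

In the new flask the curve leaves the origin flat and crosses its catalyst charge of 3.3 mol% at 1.55 min. At 3.0 min it reaches 12.3%, climbing by 0.0820 /min of the charge per minute. The parabola meets the whole charge at 8.55 min, so it has to bend before then, and the asked time lies about a third of the way there.

The forecast says 13% of target, slightly above this reckoning, and 75% of saturation, holding that “the rate looks roughly first order in catalyst”.

The flask gives 13.3% of target and 92.5% of saturation, under this scheme:

    starting material + dissolved gas + catalyst → catalyst + target (k = 1260 /M²/s)
    solid substrate ⇌ starting material, rate k2*(cs2 - [starting material]) while solid is left; crystals form when [starting material] > cs2 (solubility = 15.0 mM, k = 0.00561 /s)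
    gas phase ⇌ dissolved gas, rate k3*(csat - [dissolved gas]) (kL = 0.112 /s)
    target → over-reaction product (k = 9.28 × 10⁻⁴ /s)

Read back from the flask, the first-turnover time is 1.49 min, close to the 1.55 min carried over. A neighbouring flask with 8.2 mol% of catalyst, read at the same 3.0 min, is reckoned at 30.6% with that carried time. It holds 21.6%, less than the reckoning, so its own first-turnover time is 1.85 min. At 3.0 min its starting material stands at 8.75% of the charge, against 14.6% in the flask at the same time.

(The readings stem from a simulated flask with made-up constants; the scatter is artificial.)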